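## Retrosynthetic overview

- The two O–S bonds (at O3 and O3') are made late, on a flavonol whose only free hydroxyls are 3-OH and 3'-OH. O5 and O4' are benzyl ethers, removed by hydrogenolysis after sulfation.
- O3 is traced back to the C3–H of a flavone (lithiation, borate, peroxide). O3' travels as a MOM ether, orthogonal to benzyl.
- Ring C is cut at three bonds at once (C4a–C4, C4–C3, O1–C2). This gives 2-iodo-5-methoxyresorcinol, carbon monoxide (C4) and a 3,4-dioxygenated phenylacetylene (C3, C2, ring B).
- Feature used: in ring A, C4a lies on the mirror line through C7 and its methoxy group, and both neighbours, C5 and C8a, bear oxygen. An unprotected symmetric iodoresorcinol therefore serves; either hydroxyl closes to the same flavone and the other becomes 5-OH.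
- Ring order: rings A and B are bought; ring C is the only ring formed.

Key step: step 4

Remark: the target has no stereocentre, stereogenic axis or configured double bond, so there is no enantiomer to select; it is drawn as the free bis(hydrogen sulfate), which is released from its storable dipotassium salt only in the last step.

## Route

Step 1
Reactants: 1 5-methoxyresorcinol
Product: 2 2-iodo-5-methoxybenzene-1,3-diol
Conditions: I2 (1.0 equiv), NaHCO3 (1.1 equiv), H2O–THF, 0 °C to rt
Reagents that add atoms: iodine, II
Why: Electrophilic aromatic iodination of the resorcinol monoanion, which under aqueous bicarbonate enters between the two hydroxyls as with resorcinol and orcinol; that carbon is here also para to the methoxy group, one equivalent of iodine at 0 °C limits di-iodination, and the symmetric isomer should be separable from any 4-iodo isomer by crystallisation or chromatography.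

Step 2
Reactants: 3 4-(benzyloxy)-3-hydroxybenzaldehyde
Product: 4 4-(benzyloxy)-3-(methoxymethoxy)benzaldehyde
Conditions: MOMCl, K2CO3, DMF, 0 °C to rt
Reagents that add atoms: chloromethyl methyl ether, COCCl
Why: Williamson-type O-alkylation (MOM ether formation) of the only free phenol, under carbonate conditions that leave the aldehyde and the benzyl ether untouched.

Step 3
Reactants: 4 4-(benzyloxy)-3-(methoxymethoxy)benzaldehyde; 5 dimethyl (1-diazo-2-oxopropyl)phosphonate
Product: 6 1-(benzyloxy)-4-ethynyl-2-(methoxymethoxy)benzene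
Conditions: K2CO3, MeOH, rt
Reagents that add atoms: dimethyl (1-diazo-2-oxopropyl)phosphonate 5, COP(=O)(OC)C(=[N+]=[N-])C(C)=O (its diazo carbon becomes the terminal alkyne carbon)
Why: Ohira–Bestmann variant of the Seyferth–Gilbert homologation, in which methanolysis of 5 frees the diazomethylphosphonate anion, this olefinates the non-enolisable aldehyde, and loss of N2 with a 1,2-hydrogen shift gives the terminal alkyne under conditions inert to MOM and benzyl ethers.

Step 4
Reactants: 2 2-iodo-5-methoxybenzene-1,3-diol; 6 1-(benzyloxy)-4-ethynyl-2-(methoxymethoxy)benzene; 7 carbon monoxide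
Product: 10 4'-benzyloxy-5-hydroxy-7-methoxy-3'-(methoxymethoxy)flavone, via hydroxyaryl ynone 8 (not isolated), via diethylamino enaminone 9 (not isolated)
Conditions: PdCl2(dppf) (5 mol %), CO (5 bar), Et2NH–DMF, 80 °C, no copper
Reagents that add atoms: carbon monoxide 7, [C-]#[O+]; diethylamine, CCNCC (present only in intermediate 9, lost again)
Why: Pd(0) inserts into the C–I bond of 2, CO migrates in to give the aroylpalladium species, and the amine-deprotonated alkyne 6 displaces iodide on palladium so that reductive elimination delivers ynone 8 (bonds C4a–C4 and C4–C3). Diethylamine then adds reversibly to C2 of 8 to give the push–pull enaminone 9, a flanking phenol attacks the same carbon and the amine leaves (bond O1–C2), so ring C closes in the 6-endo mode (6-endo-dig counted on 8, addition–elimination on 9). The closest known reaction type is the palladium-catalysed carbonylative Sonogashira annulation of 2-iodophenols with terminal arylacetylenes in a secondary amine, which gives flavones. No stereocentre is formed. Three selectivities are needed: ring size (flavone against the 5-exo aurone) is set by the enaminone pathway, which makes C2 the only electrophilic carbon; carbonylative against direct alkynylation is favoured by CO pressure, the absence of copper and the fast migration of an electron-rich aryl group to CO; capture of the acyl complex by alkyne rather than by amine is helped by the two ortho substituents that shield the acyl carbon. Regiochemistry does not arise, because the two hydroxyls of 2 are mirror images across the I–C2···C5–OMe line, and the one left over becomes the hydrogen-bonded 5-OH.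

Step 5
Reactants: 10 4'-benzyloxy-5-hydroxy-7-methoxy-3'-(methoxymethoxy)flavone
Product: 11 5,4'-bis(benzyloxy)-7-methoxy-3'-(methoxymethoxy)flavone
Conditions: BnBr, K2CO3, cat. Bu4NI, DMF, 70 °C
Reagents that add atoms: benzyl bromide, BrCc1ccccc1
Why: Williamson etherification of the only acidic site left, where the hydrogen bond to C4=O slows the reaction but should yield to carbonate in warm DMF with iodide catalysis.

Step 6
Reactants: 11 5,4'-bis(benzyloxy)-7-methoxy-3'-(methoxymethoxy)flavone
Product: 14 5,4'-bis(benzyloxy)-3-hydroxy-7-methoxy-3'-(methoxymethoxy)flavone, via 3-lithioflavone 12 (not isolated), via lithium trimethoxyborate 13 (not isolated)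
Conditions: LDA (1.5 equiv), THF, −78 °C; B(OMe)3, −78 to 0 °C; AcOH, 30% H2O2, 0 °C to rt
Reagents that add atoms: hydrogen peroxide, OO (the new O3); lithium diisopropylamide, [Li+].CC(C)[N-]C(C)C (lithium in 12 and 13 only); trimethyl borate, COB(OC)OC (in 13 only)
Why: Lithiation–borylation–oxidation as known for flavones, in which LDA removes the vinylic C3–H next to the coordinating carbonyl (it is too weak a base for aryl or benzylic C–H at −78 °C), the borate fixes the anion before it can ring-open, and peroxide in weakly acidic medium effects the C-to-O 1,2-shift without harm to the MOM or benzyl ethers.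

Step 7
Reactants: 14 5,4'-bis(benzyloxy)-3-hydroxy-7-methoxy-3'-(methoxymethoxy)flavone
Product: 15 5,4'-bis(benzyloxy)-3,3'-dihydroxy-7-methoxyflavone
Conditions: 2 M aq HCl, MeOH–THF, 40 °C
Reagents that add atoms: none
Why: Acid-catalysed acetal hydrolysis, since the MOM acetal ionises far more readily than the benzyl aryl ethers, which need much stronger acid.

Step 8
Reactants: 15 5,4'-bis(benzyloxy)-3,3'-dihydroxy-7-methoxyflavone
Product: 17 dipotassium 5,4'-bis(benzyloxy)-7-methoxyflavone-3,3'-diyl disulfate, via bis(pyridinium) disulfate 16 (not isolated)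
Conditions: SO3·pyridine (excess), pyridine, 45 °C; then KOH, MeOH–H2O, 0 °C, to pH 8; Sephadex LH-20 or C18
Reagents that add atoms: sulfur trioxide–pyridine complex, O=S(=O)([O-])[n+]1ccccc1; potassium hydroxide, [K+].[OH-]
Why: O-sulfation of phenolic and enolic hydroxyls with a sulfur trioxide–amine complex, where excess reagent can be used because only O3 and O3' are free and the complex is too mild for ring sulfonation, and cation exchange gives the stable potassium salt.

Step 9
Reactants: 17 dipotassium 5,4'-bis(benzyloxy)-7-methoxyflavone-3,3'-diyl disulfate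
Product: 18 dipotassium salt of the target
Conditions: H2 (1 atm), 10% Pd/C, MeOH–H2O, rt
Reagents that add atoms: none
Why: Catalytic hydrogenolysis of both benzyl aryl ethers in neutral medium, where aryl sulfate salts, the methyl ether and the tetrasubstituted C2=C3 bond of the flavonol are not attacked.

Step 10
Reactants: 18 dipotassium salt of the target
Product: 19 target (free bis(hydrogen sulfate))
Conditions: load on C18 in ice-cold 0.05 M aq HCl, wash with the same acid then a little ice water, elute with MeOH–H2O, freeze-dry, store cold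
Reagents that add atoms: none
Why: Plain cation exchange by acidification, in which potassium is washed out as its chloride while the flavonoid stays on the reversed phase, and the short contact at 0 °C keeps the slow acid-catalysed hydrolysis of the aryl sulfates in check.

## Compound list

1 | 5-methoxyresorcinol (5-methoxybenzene-1,3-diol) | COc1cc(O)cc(O)c1 | starting material
2 | 2-iodo-5-methoxybenzene-1,3-diol | COc1cc(O)c(I)c(O)c1 | intermediate
3 | 4-(benzyloxy)-3-hydroxybenzaldehyde | O=Cc1ccc(OCc2ccccc2)c(O)c1 | starting material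
4 | 4-(benzyloxy)-3-(methoxymethoxy)benzaldehyde | O=Cc1ccc(OCc2ccccc2)c(OCOC)c1 | intermediate
5 | dimethyl (1-diazo-2-oxopropyl)phosphonate | COP(=O)(OC)C(=[N+]=[N-])C(C)=O | starting material
6 | 1-(benzyloxy)-4-ethynyl-2-(methoxymethoxy)benzene | C#Cc1ccc(OCc2ccccc2)c(OCOC)c1 | intermediate
7 | carbon monoxide | [C-]#[O+] | starting material
8 | 3-[4-(benzyloxy)-3-(methoxymethoxy)phenyl]-1-(2,6-dihydroxy-4-methoxyphenyl)prop-2-yn-1-one (not isolated) | COc1cc(O)c(C(=O)C#Cc2ccc(OCc3ccccc3)c(OCOC)c2)c(O)c1 | intermediate
9 | (E)-3-[4-(benzyloxy)-3-(methoxymethoxy)phenyl]-3-(diethylamino)-1-(2,6-dihydroxy-4-methoxyphenyl)prop-2-en-1-one (not isolated; the geometry has no bearing on the closure) | COc1cc(O)c(C(=O)/C=C(/N(CC)CC)c2ccc(OCc3ccccc3)c(OCOC)c2)c(O)c1 | intermediate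
10 | 4'-benzyloxy-5-hydroxy-7-methoxy-3'-(methoxymethoxy)flavone | COc1cc(O)c2c(=O)cc(-c3ccc(OCc4ccccc4)c(OCOC)c3)oc2c1 | intermediate
11 | 5,4'-bis(benzyloxy)-7-methoxy-3'-(methoxymethoxy)flavone | COc1cc(OCc2ccccc2)c2c(=O)cc(-c3ccc(OCc4ccccc4)c(OCOC)c3)oc2c1 | intermediate
12 | 3-lithio derivative of 11 (not isolated) | COc1cc(OCc2ccccc2)c2c(=O)c([Li])c(-c3ccc(OCc4ccccc4)c(OCOC)c3)oc2c1 | intermediate
13 | lithium trimethoxy(flavon-3-yl)borate derived from 12 (not isolated) | COc1cc(OCc2ccccc2)c2c(=O)c([B-](OC)(OC)OC)c(-c3ccc(OCc4ccccc4)c(OCOC)c3)oc2c1.[Li+] | intermediate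
14 | 5,4'-bis(benzyloxy)-3-hydroxy-7-methoxy-3'-(methoxymethoxy)flavone | COc1cc(OCc2ccccc2)c2c(=O)c(O)c(-c3ccc(OCc4ccccc4)c(OCOC)c3)oc2c1 | intermediate
15 | 5,4'-bis(benzyloxy)-3,3'-dihydroxy-7-methoxyflavone | COc1cc(OCc2ccccc2)c2c(=O)c(O)c(-c3ccc(OCc4ccccc4)c(O)c3)oc2c1 | intermediate
16 | bis(pyridinium) 5,4'-bis(benzyloxy)-7-methoxyflavone-3,3'-diyl disulfate (not isolated) | COc1cc(OCc2ccccc2)c2c(=O)c(OS(=O)(=O)[O-])c(-c3ccc(OCc4ccccc4)c(OS(=O)(=O)[O-])c3)oc2c1.c1cc[nH+]cc1.c1cc[nH+]cc1 | intermediate
17 | dipotassium 5,4'-bis(benzyloxy)-7-methoxyflavone-3,3'-diyl disulfate | COc1cc(OCc2ccccc2)c2c(=O)c(OS(=O)(=O)[O-])c(-c3ccc(OCc4ccccc4)c(OS(=O)(=O)[O-])c3)oc2c1.[K+].[K+] | intermediate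
18 | dipotassium salt of the target | COc1cc(O)c2c(=O)c(OS(=O)(=O)[O-])c(-c3ccc(O)c(OS(=O)(=O)[O-])c3)oc2c1.[K+].[K+] | intermediate
19 | target | COc1cc(O)c2c(=O)c(OS(=O)(=O)O)c(-c3ccc(O)c(OS(=O)(=O)O)c3)oc2c1 | target

## Step count and risks

Total step count: 10. Longest linear sequence: 9 steps (3 to 19, steps 2 to 10).

**Step 4.**
- What may go wrong: oxidative addition into the electron-rich, doubly ortho-substituted C–I bond of the phenoxide may be slow. That leaves room for hydrodeiodination, CO-free alkynylation followed by 5-endo closure, capture of the acylpalladium by diethylamine, or 5-exo closure.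
- Fallback, from 2 and 6, back to the route at 10:
  - 2 is acetylated (Ac2O, pyridine) to 2-iodo-5-methoxy-1,3-phenylene diacetate F1, a less electron-rich iodide that cannot ionise.
  - Carbonylative Sonogashira coupling of F1 with 6 under a tertiary amine (PdCl2(PPh3)2, Et3N, CO, THF) cannot lead to aminocarbonylation or cyclisation. It should stop at the isolable 2-{3-[4-(benzyloxy)-3-(methoxymethoxy)phenyl]prop-2-ynoyl}-5-methoxy-1,3-phenylene diacetate F2.
  - In a separate, metal-free operation, Et2NH in EtOH removes both acetates by aminolysis and carries the freed ynone 8 through 9 to 10.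

**Step 6.**
- What may go wrong: deprotonation at C3 may be incomplete, the lithiated pyranone may ring-open by β-elimination of the phenoxide on warming, or the amide may add at C2.
- Fallback, from 11, back to the route at 14:
  - The C2=C3 bond is epoxidised with dimethyldioxirane (acetone–CH2Cl2, 0 °C) to racemic 5,4'-bis(benzyloxy)-7-methoxy-3'-(methoxymethoxy)flavone 2,3-epoxide F3.
  - A trace of p-TsOH in CH2Cl2 opens F3 at the oxygen- and aryl-stabilised C2, and loss of H3 gives flavonol 14.
  - Any loss of the MOM group at this point only anticipates step 7.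

**Step 8.**
- What may go wrong: sulfation of the hydrogen-bonded, flanked 3-OH may be incomplete, the resulting polar salt mixtures may be hard to separate, and sulfate may be lost during isolation.
- Fallback, from 15, back to the route at 17:
  - Both hydroxyls are converted with 2,2,2-trichloroethyl chlorosulfate (Et3N, DMAP, THF) into the neutral 5,4'-bis(benzyloxy)-7-methoxyflavone-3,3'-diyl bis(2,2,2-trichloroethyl sulfate) F4, which can be purified on silica.
  - Reductive fragmentation (Zn, HCO2NH4, MeOH) gives diammonium 5,4'-bis(benzyloxy)-7-methoxyflavone-3,3'-diyl disulfate F5.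
  - KOH (2 equiv) in MeOH–H2O, with ammonia driven off on evaporation, gives 17.

## Further compounds

F1 | step 4 | 2-iodo-5-methoxy-1,3-phenylene diacetate | COc1cc(OC(C)=O)c(I)c(OC(C)=O)c1
F2 | step 4 | 2-{3-[4-(benzyloxy)-3-(methoxymethoxy)phenyl]prop-2-ynoyl}-5-methoxy-1,3-phenylene diacetate | COc1cc(OC(C)=O)c(C(=O)C#Cc2ccc(OCc3ccccc3)c(OCOC)c2)c(OC(C)=O)c1
F3 | step 6 | 5,4'-bis(benzyloxy)-7-methoxy-3'-(methoxymethoxy)flavone 2,3-epoxide (racemic, cis-fused, relative configuration shown) | O=C1[C@H]2O[C@@]2(c2ccc(OCc3ccccc3)c(OCOC)c2)Oc2cc(OC)cc(OCc3ccccc3)c21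
F4 | step 8 | 5,4'-bis(benzyloxy)-7-methoxyflavone-3,3'-diyl bis(2,2,2-trichloroethyl sulfate) | COc1cc(OCc2ccccc2)c2c(=O)c(OS(=O)(=O)OCC(Cl)(Cl)Cl)c(-c3ccc(OCc4ccccc4)c(OS(=O)(=O)OCC(Cl)(Cl)Cl)c3)oc2c1
F5 | step 8 | diammonium 5,4'-bis(benzyloxy)-7-methoxyflavone-3,3'-diyl disulfate | COc1cc(OCc2ccccc2)c2c(=O)c(OS(=O)(=O)[O-])c(-c3ccc(OCc4ccccc4)c(OS(=O)(=O)[O-])c3)oc2c1.[NH4+].[NH4+]
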